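**Remarks before the route**

- Atom labels used throughout: ring A = C1' (C=O), C2' (acetyl), C3' (OH), C4' (stereocentre with CH3 and geranyl), C5' (OH), C6'; bridge = C7'; chromene = O1, C2, C3, C4, C4a, C5–C8, C8a (ring B = C4a–C8a, ring C = the pyran); geranyl = C1''–C8''.
- Assumption on tautomers: 16 is drawn as the tautomer of the given SMILES (C2'=C3' and C5'=C6' enols, C1'=O). The descriptor R at C4' refers to this drawing; the tautomers interconvert and C4', which has no hydrogen, is not affected.
- Assumption on induction: the sense of induction of the chiral ligand in step 8 cannot be derived with certainty for this nucleophile. The (S,S) ligand is written as the working choice; its commercial enantiomer takes its place if the induction proves opposite.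

## Analysis of the target

Compound 16 (C35H44O8) is a methylene-bridged pair of acylphloroglucinol units. Ring A (C1'–C6') is a cyclohexa-2,5-dienone at the oxidation level of an acylfilicinic acid; the methylene C7' links its C6' to C8 of the fully substituted benzene ring B, which carries 5-OH, 6-butanoyl, 7-OH and the fused 2,2-dimethyl-2H-pyran ring C (O1, C2, C3=C4). The only stereocentre is C4' (R), an all-carbon quaternary centre in ring A that bears a methyl group and the (E)-geranyl chain. It is flanked by the enol carbons C3' and C5' and is stereogenic only because C2' carries the acetyl group and C6' the bridge. There is therefore no second stereocentre to relay from and no hydrogen to equilibrate, and the two sides a reagent must tell apart differ only from the second ring atom onwards. The feature the plan is built on: ring A has exactly the substitution pattern and oxidation level of an aromatic acylphloroglucinol that has been C-alkylated at C4', so ring A is a dearomatised benzene ring and C4' was one of its sp2 atoms. Sensitive groups are the acid-labile chromene alkene C3=C4, the two trisubstituted alkenes of the chain (the C2''=C3'' geometry must stay E), the strongly acidic, chelating enolised triketone (retro-Claisen under hot alkali), the bridge (exchange between rings under hot base) and the air-sensitive polyphenol. The hard points are four: enantiocontrol at C4'; alkylating a methyl-bearing ring carbon rather than a free ring CH; a cross-selective bridge between two different phloroglucinol units; and a pyran oxygen that must be the one para to the butanoyl group (O1 on C8a, next to C8).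

## Retrosynthetic reasoning

**16 ⇒ 13 + 15 (cut C4'–C1'').** This single bond removes the stereocentre, the C10 chain and the non-aromatic character of ring A together. The precursor 13 is achiral, flat and fully aromatic. In 13 all three nucleophilic carbons of ring A are already substituted (C2' acetyl, C4' methyl, C6' bridge), so a C-allylation cannot end in an aromatic product and must dearomatise. In a monomer the free ring CH would react first; here the bridge itself serves as the blocking group. The forward reaction, a catalytic enantioselective dearomative allylation, has to attach C1'' of 15 with the E double bond intact. It must do so at C4' rather than at C6', on oxygen or on ring B, and on one face of ring A.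

**13 ⇒ 8 + 11 (cut C6'–C7').** At the aromatic stage each partner has one free ring carbon (C8 of 6; C5 of 11, which becomes C6'), so the site is not in question. Cross-selectivity is obtained by placing C7' on one partner only, as the aminomethyl group of 8. Loss of the amine gives the o-quinone methide 12, which the more nucleophilic 11 captures. Making the bridge before dearomatisation also keeps the fragile triketone out of this step.

**8 ⇒ 6 + 7 (cut C8–C7').** A phenolic Mannich reaction with the preformed iminium salt 7 at the only free ring carbon of 6.

**6 ⇒ 5 ⇒ 3 + 4 (cut C4–C4a, then O1–C2).** Annulations that pass through a C-bound C5 unit flanked by two free hydroxyls can close onto the para or an ortho oxygen and can give the 8-acyl isomer. Here the oxygen is chosen first: the para hydroxyl of 3, the most acidic and the only one not hydrogen-bonded to the ketone, is etherified with 4. The ring is then closed by C–C bond formation with the ether bond left intact (π-acid-catalysed hydroarylation of 5). O1 is thus by necessity para to the butanoyl group, and the two ortho carbons of 5 are equivalent.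

**3 ⇒ 1 + 2; 11 ⇒ 9 + 10; 15 ⇒ 14.** Friedel–Crafts acylations of symmetric triols, in which all reactive positions are equivalent, and activation of the commercial allylic alcohol 14 as its carbonate.

## Alternatives that were turned down

**Alternative 1:** the textbook route. The bridge is cut last (C6'–C7' and C7'–C8), giving the dearomatised monomer A1, formaldehyde and 6. Forward: dearomative geranylation of 11 at its methyl-bearing carbon to A1, then a one-carbon condensation of A1 with 6. Turned down for three reasons:
- 11 has a free ring CH, which is the less hindered and more reactive carbon, so the aromatic C-geranyl isomer A2 should dominate over A1.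
- An asymmetric catalyst would have to work against that regiochemical preference, on a ring whose flanks differ only as acetyl versus hydrogen.
- Condensing two different nucleophiles with formaldehyde also gives both symmetric dimers, and the strongly acidic A1 is the partner most prone to self-dimerise. A directed variant would cost the steps the route appears to save.

**Alternative 2:** desymmetrisation. The achiral trione A3 has a mirror plane through C1' and C4'. Forward key step: catalyst-controlled addition of one of its two enantiotopic ring CH carbons to the o-quinone methide 12 to give the des-acetyl compound A4, followed by C-acetylation. Turned down for three reasons: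
- The groups that make the two carbons enantiotopic (CH3 versus the CH2 of geranyl) sit two bonds from the reacting carbon and differ little in size; no catalyst type is known to read this difference.
- A4 is still nucleophilic at the second ring CH, so double addition competes.
- A3 would have to be made from 9 by geranylation at the methyl-bearing carbon in the presence of two free ring CH positions, and the late C-acetylation adds a step on a sensitive compound.

**Alternative 3:** de novo construction of ring A. The prochiral malonate A5 is desymmetrised enzymatically to the half-ester A6, extended to the triketo ester A7, and ring A is closed by a Dieckmann condensation (C5'–C6'), followed by C-acetylation at C2'. Turned down for three reasons: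
- The route to ring A alone would be longer than the whole sequence below, and ring B would need phenol protection.
- A7 contains a quaternary, non-enolisable 1,3-dicarbonyl unit, which is prone to retro-Claisen cleavage under the alkoxide conditions of the Dieckmann step.
- The two carbonyl arms at the stereocentre must stay differentiated through every step; any symmetrising event erases the stereochemical information.

Key step: step 8

## Route

Step 1
Reactants: 1 phloroglucinol (benzene-1,3,5-triol); 2 butanoyl chloride
Product: 3 1-(2,4,6-trihydroxyphenyl)butan-1-one
Conditions: AlCl3 (4 equiv), PhNO2/CH2Cl2, 0 → 45 °C; then ice/1 M HCl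
Reagents that add atoms: none
Why: Friedel–Crafts C-acylation of the electron-rich triol; the three ring CH positions of 1 are equivalent, and the first acyl group, held as an aluminium chelate, deactivates the ring so that mono-acylation should be clean.

Step 2
Reactants: 3 1-(2,4,6-trihydroxyphenyl)butan-1-one; 4 3-chloro-3-methylbut-1-yne
Product: 5 1-[2,6-dihydroxy-4-(2-methylbut-3-yn-2-yloxy)phenyl]butan-1-one
Conditions: 4 (1.05 equiv), CuCl2·2H2O (1 mol%), DBU (1.05 equiv), MeCN, −5 → 0 °C
Reagents that add atoms: none
Why: Copper-catalysed propargylic etherification of a phenol with a tertiary propargylic chloride (copper allenylidene pathway). The 4-OH of 3 is the most acidic hydroxyl and the only one not hydrogen-bonded to the ketone, so one equivalent of base and electrophile should etherify it alone, which fixes the future pyran oxygen.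

Step 3
Reactants: 5 1-[2,6-dihydroxy-4-(2-methylbut-3-yn-2-yloxy)phenyl]butan-1-one
Product: 6 1-(5,7-dihydroxy-2,2-dimethyl-2H-chromen-6-yl)butan-1-one
Conditions: Ph3PAuNTf2 (3 mol%), CH2Cl2, rt
Reagents that add atoms: none
Why: Gold(I)-catalysed intramolecular hydroarylation (6-endo-dig) of an aryl propargyl ether to a 2H-chromene. The O–C2 bond is not broken, so the pyran oxygen is by necessity the one para to the butanoyl group, and the two ortho carbons of the ether are equivalent, so one chromene should form.

Step 4
Reactants: 6 1-(5,7-dihydroxy-2,2-dimethyl-2H-chromen-6-yl)butan-1-one; 7 N,N-dimethylmethyleneiminium iodide (Eschenmoser's salt)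
Product: 8 1-{8-[(dimethylamino)methyl]-5,7-dihydroxy-2,2-dimethyl-2H-chromen-6-yl}butan-1-one
Conditions: 7 (1.05 equiv), Et3N (1.1 equiv), CH2Cl2, 0 °C → rt
Reagents that add atoms: none
Why: Phenolic Mannich reaction with a preformed iminium salt; C8 is the only unsubstituted ring carbon of 6 and lies ortho to 7-OH and para to 5-OH, so aminomethylation can occur only there.

Step 5
Reactants: 9 2-methylbenzene-1,3,5-triol; 10 acetyl chloride
Product: 11 1-(2,4,6-trihydroxy-3-methylphenyl)ethan-1-one
Conditions: AlCl3 (4 equiv), PhNO2/CH2Cl2, 0 → 45 °C; then ice/1 M HCl
Reagents that add atoms: none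
Why: Friedel–Crafts acylation; the two free ring positions of 9 are equivalent, so a single regioisomer should result.

Step 6
Reactants: 8 1-{8-[(dimethylamino)methyl]-5,7-dihydroxy-2,2-dimethyl-2H-chromen-6-yl}butan-1-one; 11 1-(2,4,6-trihydroxy-3-methylphenyl)ethan-1-one
Product: 13 1-{3-[(6-butanoyl-5,7-dihydroxy-2,2-dimethyl-2H-chromen-8-yl)methyl]-2,4,6-trihydroxy-5-methylphenyl}ethan-1-one, via o-quinone methide 12 (not isolated)
Conditions: 11 (1.5 equiv), 1,4-dioxane, 90 °C, N2 stream
Reagents that add atoms: none
Why: Thermal loss of dimethylamine from the ortho-hydroxybenzylamine 8 gives the o-quinone methide 12 (Mannich-base amine exchange). C5 of 11, its only free ring carbon, captures 12 in a Friedel–Crafts-type conjugate addition and the ring rearomatises; because the bridging carbon sits on one partner only and 11 is in excess, symmetric dimers should be minor.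

Step 7
Reactants: 14 geraniol, (2E)-3,7-dimethylocta-2,6-dien-1-ol
Product: 15 (2E)-3,7-dimethylocta-2,6-dien-1-yl methyl carbonate
Conditions: ClCO2Me (1.2 equiv), pyridine, CH2Cl2, 0 °C
Reagents that add atoms: methyl chloroformate, COC(=O)Cl
Why: O-Acylation of a primary allylic alcohol with a chloroformate; no allylic transposition is possible under these conditions and the E double bond is untouched.

Step 8
Reactants: 13 1-{3-[(6-butanoyl-5,7-dihydroxy-2,2-dimethyl-2H-chromen-8-yl)methyl]-2,4,6-trihydroxy-5-methylphenyl}ethan-1-one; 15 (2E)-3,7-dimethylocta-2,6-dien-1-yl methyl carbonate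
Product: 16 (4R)-2-acetyl-6-[(6-butanoyl-5,7-dihydroxy-2,2-dimethyl-2H-chromen-8-yl)methyl]-4-[(2E)-3,7-dimethylocta-2,6-dien-1-yl]-3,5-dihydroxy-4-methylcyclohexa-2,5-dien-1-one (target)
Conditions: 15 (1.05 equiv), Pd2(dba)3·CHCl3 (2.5 mol%), (S,S)-DACH-phenyl Trost ligand (7.5 mol%), iPr2NEt (1.0 equiv), degassed THF, 0 °C → rt; then cold 1 M HCl work-up
Reagents that add atoms: none
Why: Proposed new method: Pd(0) with the chiral diphosphine ionises 15, with loss of CO2 and methoxide, to a cationic π-geranyl complex, and the monophenoxide of 13 at O5' (the hydroxyl para to the acetyl group and the most acidic one) attacks the unsubstituted allyl terminus from outside the metal through C4'; one equivalent of amine base keeps 13 ionised although the product is the stronger acid. The closest known reaction types are the Pd-catalysed intermolecular asymmetric allylic dearomatisation of substituted naphthols and phenols with Trost-type ligands, the racemic Pd-catalysed dearomative allylation of acylphloroglucinols at alkyl-bearing ring carbons, and the enantioselective Pd-catalysed linear prenylation and geranylation of prochiral stabilised carbon nucleophiles to quaternary centres; new is their combination on an acylphloroglucinol. No ring is closed: the step forms the C4'–C1'' bond and turns benzene ring A into the enolised cyclohexadienone. The stereocentre C4' is set by the catalyst alone, whose chiral pocket has to select one face of the flat ring A; the two flanks it reads are unlike (C5'–O−/C6'–CH2Ar against C3'–OH/C2'–acetyl), and there is no stereocentre in the substrate. Site selectivity is secured by the substrate: every nucleophilic carbon of ring A is substituted, so only dearomative attack is possible; C6' is shielded by the ortho,ortho'-disubstituted aryl group on C7'; the acyl-bearing C2' is the least nucleophilic carbon; and ring B, which has no hydroxyl para to its acyl group, stays protonated. O-Geranyl ethers that form should re-ionise under Pd(0), so the material funnels to the irreversible C–C bond. Attack at the tertiary allyl terminus would place two quaternary carbons side by side and is disfavoured, and attack at the primary terminus of the syn complex keeps the E geometry. Over-allylation is limited by the stoichiometry and by the stabilised, hindered nature of the product enolate.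

## Compound list

1 | phloroglucinol (benzene-1,3,5-triol) | Oc1cc(O)cc(O)c1 | starting material
2 | butanoyl chloride | CCCC(Cl)=O | starting material
3 | 1-(2,4,6-trihydroxyphenyl)butan-1-one | CCCC(=O)c1c(O)cc(O)cc1O | intermediate
4 | 3-chloro-3-methylbut-1-yne | CC(C)(Cl)C#C | starting material
5 | 1-[2,6-dihydroxy-4-(2-methylbut-3-yn-2-yloxy)phenyl]butan-1-one | CCCC(=O)c1c(O)cc(OC(C)(C)C#C)cc1O | intermediate
6 | 1-(5,7-dihydroxy-2,2-dimethyl-2H-chromen-6-yl)butan-1-one | CCCC(=O)c1c(O)c2c(cc1O)OC(C)(C)C=C2 | intermediate
7 | N,N-dimethylmethyleneiminium iodide (Eschenmoser's salt) | C=[N+](C)C.[I-] | starting material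
8 | 1-{8-[(dimethylamino)methyl]-5,7-dihydroxy-2,2-dimethyl-2H-chromen-6-yl}butan-1-one | CCCC(=O)c1c(O)c2c(c(CN(C)C)c1O)OC(C)(C)C=C2 | intermediate
9 | 2-methylbenzene-1,3,5-triol | Cc1c(O)cc(O)cc1O | starting material
10 | acetyl chloride | CC(Cl)=O | starting material
11 | 1-(2,4,6-trihydroxy-3-methylphenyl)ethan-1-one | CC(=O)c1c(O)c(C)c(O)cc1O | intermediate
12 | 6-butanoyl-5-hydroxy-2,2-dimethyl-8-methylidene-2H-chromen-7(8H)-one (o-quinone methide) | CCCC(=O)C1=C(O)C2=C(OC(C)(C)C=C2)C(=C)C1=O | intermediate (not isolated)
13 | 1-{3-[(6-butanoyl-5,7-dihydroxy-2,2-dimethyl-2H-chromen-8-yl)methyl]-2,4,6-trihydroxy-5-methylphenyl}ethan-1-one | CCCC(=O)c1c(O)c2c(c(Cc3c(O)c(C)c(O)c(C(C)=O)c3O)c1O)OC(C)(C)C=C2 | intermediate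
14 | geraniol, (2E)-3,7-dimethylocta-2,6-dien-1-ol | OC/C=C(\C)CCC=C(C)C | starting material
15 | (2E)-3,7-dimethylocta-2,6-dien-1-yl methyl carbonate | COC(=O)OC/C=C(\C)CCC=C(C)C | intermediate
16 | (4R)-2-acetyl-6-[(6-butanoyl-5,7-dihydroxy-2,2-dimethyl-2H-chromen-8-yl)methyl]-4-[(2E)-3,7-dimethylocta-2,6-dien-1-yl]-3,5-dihydroxy-4-methylcyclohexa-2,5-dien-1-one | CCCC(=O)c1c(O)c2c(c(CC3=C(O)[C@@](C)(C/C=C(\C)CCC=C(C)C)C(O)=C(C(C)=O)C3=O)c1O)OC(C)(C)C=C2 | target

## Step count and least certain steps

Total: 8 steps. Longest linear sequence: 6 steps (1, 2, 3, 4, 6, 8); steps 5 and 7 are one-step side branches.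

**Step 8 (key step, proposed new method).** Three things may go wrong.
- Poor facial selectivity: the catalyst must read flanks that differ only from the second ring atom onwards, and ion pairing with the ammonium cation may loosen the fit in the chiral pocket.
- Loss of site control: attack through C6', or a second allylation of the product enolate.
- Erosion of the E geometry by π–σ–π isomerisation of the allyl complex.

Fallback, from 13 back to 16, with known chemistry and stereocontrol by separation instead of catalysis: 13 is C-geranylated under the classical conditions for dearomative alkylation of acylphloroglucinols (geranyl bromide, NaOMe, MeOH, 0 °C). This should give the racemate, that is 16 together with its enantiomer, (4S)-2-acetyl-6-[(6-butanoyl-5,7-dihydroxy-2,2-dimethyl-2H-chromen-8-yl)methyl]-4-geranyl-3,5-dihydroxy-4-methylcyclohexa-2,5-dien-1-one F1. The two are separated by preparative chromatography on a chiral stationary phase to give 16.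

**Step 2.** Over-alkylation (a second etherification at an ortho hydroxyl) or C-propargylation of the electron-rich ring may compete, because the substrate is a triol. Fallback, from 3 back to 6, bypassing 5 and step 3: direct annulation of 3 with 3-methylbut-2-enal under ethylenediammonium diacetate catalysis in refluxing toluene (Knoevenagel condensation, then oxa-6π electrocyclisation). This should give 6 together with its regioisomer 1-(5,7-dihydroxy-2,2-dimethyl-2H-chromen-8-yl)butan-1-one F2, from which 6 is separated by chromatography.

**Step 3.** The π-acid may ionise the tertiary propargylic C–O bond, with loss of the C5 unit, or be sequestered by the chelating hydroxy ketone. Fallback, from 5 back to 6, by a sigmatropic instead of a π-acid mechanism: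
- 5 is acetylated (Ac2O, pyridine, DMAP) to 2-butanoyl-5-(2-methylbut-3-yn-2-yloxy)-1,3-phenylene diacetate F3.
- Heating F3 in xylene at 140 °C triggers the aryl propargyl ether Claisen rearrangement, 1,5-hydrogen shift and oxa-6π closure. Only the former ether oxygen is free to close the ring, so this should give 6-butanoyl-2,2-dimethyl-2H-chromene-5,7-diyl diacetate F4.
- Methanolysis of F4 (K2CO3, MeOH, rt) returns 6.

**Step 6.** Bridge exchange between rings, promoted by the liberated amine at 90 °C, would scramble the product to symmetric dimers, and the intermediate 12 may self-condense before 11 captures it. Fallback, from 11 and 6 back to 13, with the roles of the rings reversed: 11 is aminomethylated with 7 (Et3N, CH2Cl2) at its only free ring carbon to give 1-{3-[(dimethylamino)methyl]-2,4,6-trihydroxy-5-methylphenyl}ethan-1-one F5. This more acidic Mannich base loses dimethylamine at lower temperature (dioxane, 60–70 °C) in the presence of 6, whose C8 adds to give 13.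

## Further compounds

F1 | step 8 | (4S)-2-acetyl-6-[(6-butanoyl-5,7-dihydroxy-2,2-dimethyl-2H-chromen-8-yl)methyl]-4-[(2E)-3,7-dimethylocta-2,6-dien-1-yl]-3,5-dihydroxy-4-methylcyclohexa-2,5-dien-1-one (enantiomer of 16) | CCCC(=O)c1c(O)c2c(c(CC3=C(O)[C@](C)(C/C=C(\C)CCC=C(C)C)C(O)=C(C(C)=O)C3=O)c1O)OC(C)(C)C=C2
F2 | step 2 | 1-(5,7-dihydroxy-2,2-dimethyl-2H-chromen-8-yl)butan-1-one | CCCC(=O)c1c(O)cc(O)c2C=CC(C)(C)Oc12
F3 | step 3 | 2-butanoyl-5-(2-methylbut-3-yn-2-yloxy)-1,3-phenylene diacetate | CCCC(=O)c1c(OC(C)=O)cc(OC(C)(C)C#C)cc1OC(C)=O
F4 | step 3 | 6-butanoyl-2,2-dimethyl-2H-chromene-5,7-diyl diacetate | CCCC(=O)c1c(OC(C)=O)c2c(cc1OC(C)=O)OC(C)(C)C=C2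
F5 | step 6 | 1-{3-[(dimethylamino)methyl]-2,4,6-trihydroxy-5-methylphenyl}ethan-1-one | CC(=O)c1c(O)c(C)c(O)c(CN(C)C)c1O
A1 | alternative 1 | (4R)-2-acetyl-4-[(2E)-3,7-dimethylocta-2,6-dien-1-yl]-3,5-dihydroxy-4-methylcyclohexa-2,5-dien-1-one | O=C1C=C(O)[C@@](C)(C/C=C(\C)CCC=C(C)C)C(O)=C1C(C)=O
A2 | alternative 1 | 1-{3-[(2E)-3,7-dimethylocta-2,6-dien-1-yl]-2,4,6-trihydroxy-5-methylphenyl}ethan-1-one | CC(=O)c1c(O)c(C)c(O)c(C/C=C(\C)CCC=C(C)C)c1O
A3 | alternative 2 | 4-[(2E)-3,7-dimethylocta-2,6-dien-1-yl]-3,5-dihydroxy-4-methylcyclohexa-2,5-dien-1-one (achiral) | O=C1C=C(O)C(C)(C/C=C(\C)CCC=C(C)C)C(O)=C1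
A4 | alternative 2 | des-acetyl analogue of 16 with the same spatial arrangement at C4': 6-[(6-butanoyl-5,7-dihydroxy-2,2-dimethyl-2H-chromen-8-yl)methyl]-4-[(2E)-3,7-dimethylocta-2,6-dien-1-yl]-3,5-dihydroxy-4-methylcyclohexa-2,5-dien-1-one | CCCC(=O)c1c(O)c2c(c(CC3=C(O)[C@@](C)(C/C=C(\C)CCC=C(C)C)C(O)=CC3=O)c1O)OC(C)(C)C=C2
A5 | alternative 3 | dimethyl 2-[(2E)-3,7-dimethylocta-2,6-dien-1-yl]-2-methylpropanedioate | COC(=O)C(C)(C/C=C(\C)CCC=C(C)C)C(=O)OC
A6 | alternative 3 | (2S)-2-[(2E)-3,7-dimethylocta-2,6-dien-1-yl]-3-methoxy-2-methyl-3-oxopropanoic acid | COC(=O)[C@@](C)(C/C=C(\C)CCC=C(C)C)C(O)=O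
A7 | alternative 3 | methyl 7-(6-butanoyl-5,7-dihydroxy-2,2-dimethyl-2H-chromen-8-yl)-2-[(2E)-3,7-dimethylocta-2,6-dien-1-yl]-2-methyl-3,5-dioxoheptanoate (enantiomer drawn) | COC(=O)[C@@](C)(C/C=C(\C)CCC=C(C)C)C(=O)CC(=O)CCc1c(O)c(C(=O)CCC)c(O)c2C=CC(C)(C)Oc12
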